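Thielavin Z8 is read as the tridepside of orsellinic acid carrying six extra methyls: C3 and C5 of rings A, B and C (C1 is the carboxyl carbon), each ortho to a ring oxygen. All six aryl–CH3 bonds are made last, in one palladium-catalysed methylation of a hexabromide. Both depside esters (ring A carbonyl to O4 of ring B, ring B carbonyl to O4 of ring C) are therefore built on phenols without ortho substituents, and bromine enters where the free phenols direct it. The precursor is the hexabromo tri-orsellinate with four MOM ethers and a tert-butyl ester at C1 of ring C; this carboxyl blocks that carbon and is removed at the end.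

Key step: step 10

Remark: ring A is the terminal 2,4-dihydroxybenzoyl unit, ring B the middle unit and ring C the unit that ends without carboxyl. Loss of CO2 from the ring C acid is assumed not to be spontaneous, so deprotection (with C1 of ring C still blocked against formaldehyde and tert-butyl cations) and decarboxylation are run as separate steps.

Step 1
Reactants: 1 orsellinic acid
Product: 2 benzyl 2,4-bis(benzyloxy)-6-methylbenzoate
Conditions: BnBr (3.5 equiv), K2CO3 (4 equiv), DMF, 60 °C
Reagents that add atoms: benzyl bromide, BrCc1ccccc1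
Why: Williamson O-alkylation of the carboxylate and both phenoxides, the carboxylate reacting first so that the free acid cannot lose CO2 on warming.

Step 2
Reactants: 2 benzyl 2,4-bis(benzyloxy)-6-methylbenzoate
Product: 3 2,4-bis(benzyloxy)-6-methylbenzoic acid
Conditions: KOH, DMSO/H2O, 90 °C; then aq. HCl, 0 °C
Reagents that add atoms: potassium hydroxide, [K+].[OH-]
Why: Saponification of the di-ortho-substituted benzyl ester needs hot hydroxide in a dipolar solvent, which the benzyl ethers tolerate.

Step 3
Reactants: 1 orsellinic acid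
Product: 4 tert-butyl 2,4-dihydroxy-6-methylbenzoate (tert-butyl orsellinate)
Conditions: tert-butyl 2,2,2-trichloroacetimidate (2 equiv), THF/cyclohexane, rt
Reagents that add atoms: tert-butyl 2,2,2-trichloroacetimidate, CC(C)(C)OC(=N)C(Cl)(Cl)Cl
Why: Imidate esterification without added acid: the carboxylic acid protonates the imidate and captures the tert-butyl cation, the far less acidic phenols stay unalkylated, and room temperature avoids decarboxylation.

Step 4
Reactants: 3 2,4-bis(benzyloxy)-6-methylbenzoic acid; 4 tert-butyl orsellinate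
Product: 5 tert-butyl 4-{[2,4-bis(benzyloxy)-6-methylbenzoyl]oxy}-2-hydroxy-6-methylbenzoate (ring B–ring C didepside, ring B as bis-benzyl ether)
Conditions: DCC (1.1 equiv), DMAP (0.1 equiv), CH2Cl2, 0 °C to rt
Reagents that add atoms: none
Why: Steglich esterification that should acylate only the 4-hydroxyl of 4, because the 2-hydroxyl is hydrogen-bonded to and flanked by the ester carbonyl, the usual selectivity of orsellinate depside couplings.

Step 5
Reactants: 5 ring B–ring C didepside bis-benzyl ether
Product: 6 tert-butyl 4-[(2,4-dihydroxy-6-methylbenzoyl)oxy]-2-hydroxy-6-methylbenzoate (tert-butyl lecanorate)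
Conditions: H2 (1 atm), Pd/C, EtOAc, rt
Reagents that add atoms: none
Why: Hydrogenolysis of the two benzyl ethers, to which the aryl ester and the tert-butyl ester are inert.

Step 6
Reactants: 3 2,4-bis(benzyloxy)-6-methylbenzoic acid; 6 tert-butyl lecanorate
Product: 7 tert-butyl 4-{[4-{[2,4-bis(benzyloxy)-6-methylbenzoyl]oxy}-2-hydroxy-6-methylbenzoyl]oxy}-2-hydroxy-6-methylbenzoate (tridepside, ring A as bis-benzyl ether)
Conditions: DCC (1.1 equiv), DMAP (0.1 equiv), CH2Cl2, 0 °C to rt
Reagents that add atoms: none
Why: Second Steglich esterification, selective because the 4-hydroxyl of ring B is the only one of the three phenols in 6 that is not chelated to an ortho ester carbonyl.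

Step 7
Reactants: 7 tridepside bis-benzyl ether
Product: 8 tert-butyl 4-{[4-[(2,4-dihydroxy-6-methylbenzoyl)oxy]-2-hydroxy-6-methylbenzoyl]oxy}-2-hydroxy-6-methylbenzoate (tert-butyl gyrophorate, the tri-orsellinate tetraphenol)
Conditions: H2 (1 atm), Pd/C, EtOAc, rt
Reagents that add atoms: none
Why: Hydrogenolysis of the benzyl ethers frees the ring A phenols without touching either depside ester or the tert-butyl ester.

Step 8
Reactants: 8 tert-butyl gyrophorate
Product: 9 tert-butyl 3,5-dibromo-4-{[3,5-dibromo-4-[(3,5-dibromo-2,4-dihydroxy-6-methylbenzoyl)oxy]-2-hydroxy-6-methylbenzoyl]oxy}-2-hydroxy-6-methylbenzoate (hexabromo tetraphenol)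
Conditions: NBS (6.3 equiv), DMF, 0 °C to rt, dark; aq. Na2S2O3 work-up
Reagents that add atoms: N-bromosuccinimide, O=C1CCC(=O)N1Br
Why: Electrophilic aromatic bromination in which C3 and C5 are the only unsubstituted carbons of each ring and each lies ortho or para to a free phenol, so exhaustive substitution should converge on one product without strong acid that would threaten the tert-butyl ester.

Step 9
Reactants: 9 hexabromo tetraphenol
Product: 10 tert-butyl 3,5-dibromo-4-{[3,5-dibromo-4-{[3,5-dibromo-2,4-bis(methoxymethoxy)-6-methylbenzoyl]oxy}-2-(methoxymethoxy)-6-methylbenzoyl]oxy}-2-(methoxymethoxy)-6-methylbenzoate (protected hexabromide)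
Conditions: MOMCl (6 equiv), iPr2NEt (8 equiv), Bu4NI (cat.), CH2Cl2, 0 °C to rt
Reagents that add atoms: chloromethyl methyl ether, COCCl
Why: O-alkylation of the four phenols with the small, highly electrophilic chloromethyl ether, the ortho bromines making the phenols acidic enough for an amine base that leaves the aryl esters alone.

Step 10
Reactants: 10 protected hexabromide; 11 trimethylboroxine (4 equiv)
Product: 12 tert-butyl 4-{[4-{[2,4-bis(methoxymethoxy)-3,5,6-trimethylbenzoyl]oxy}-2-(methoxymethoxy)-3,5,6-trimethylbenzoyl]oxy}-2-(methoxymethoxy)-3,5,6-trimethylbenzoate (protected hexamethyl tridepside)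
Conditions: Pd(OAc)2 (30 mol %), SPhos (60 mol %), K3PO4 (12 equiv), H2O (12 equiv), toluene, 100 °C, Ar
Reagents that add atoms: trimethylboroxine, CB1OB(C)OB(C)O1
Why: Suzuki–Miyaura methylation: monoligated zerovalent palladium bearing SPhos adds oxidatively to each aryl–Br bond, the phosphate-activated methylboron species hands its CH3 to divalent palladium, and reductive elimination releases the aryl–CH3 bond, the cycle running six times on one molecule. The closest known reaction type is the methylation of di-ortho-substituted aryl bromides with trimethylboroxine or methylboronic acid under dialkylbiarylphosphine ligands, together with exhaustive methylation of polybromoarenes. No ring is closed and no stereocenter is created, so the only selectivities needed are chemoselectivity for C–Br over the two aryl ester C–O bonds and complete conversion at all six sites. The substrate secures the first by having every phenol capped as a MOM ether, so that no phenoxide can attack a depside ester or bind palladium, and by the 2,6-disubstitution of both benzoyl carbonyls, which shuts out phosphate or hydroxide. It secures the second because each bromine sits on an ester-bearing ring that favours oxidative addition, because methyl has no beta-hydrogen, and because excess boroxine keeps transmetalation ahead of protodebromination.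

Step 11
Reactants: 12 protected hexamethyl tridepside
Product: 13 4-{[4-[(2,4-dihydroxy-3,5,6-trimethylbenzoyl)oxy]-2-hydroxy-3,5,6-trimethylbenzoyl]oxy}-2-hydroxy-3,5,6-trimethylbenzoic acid
Conditions: TFA/CH2Cl2/H2O (10:10:1), 0 °C to rt
Reagents that add atoms: none
Why: Acidolysis (acetal hydrolysis of the four aryl MOM ethers and alkyl–oxygen cleavage of the tert-butyl ester) at a stage where every ring carbon is still substituted, so the released formaldehyde and tert-butyl cation find no free aromatic position and the doubly hindered aryl esters stay intact.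

Step 12
Reactants: 13 hexamethyl tridepside acid
Product: 14 thielavin Z8, 3-hydroxy-2,5,6-trimethylphenyl 4-[(2,4-dihydroxy-3,5,6-trimethylbenzoyl)oxy]-2-hydroxy-3,5,6-trimethylbenzoate
Conditions: Ag2CO3 (10 mol %), AcOH (5 mol %), DMSO, 120 °C, Ar
Reagents that add atoms: none
Why: Silver-catalysed protodecarboxylation of an ortho-substituted benzoic acid: the ring C carboxylate, flanked by the 2-hydroxyl and the 6-methyl, should lose CO2 to an aryl–silver species that is protonated, and it is the only free acid in the molecule.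

Compound list
1 | orsellinic acid (2,4-dihydroxy-6-methylbenzoic acid) | Cc1cc(O)cc(O)c1C(=O)O | starting material
2 | benzyl 2,4-bis(benzyloxy)-6-methylbenzoate | Cc1cc(OCc2ccccc2)cc(OCc2ccccc2)c1C(=O)OCc1ccccc1 | intermediate
3 | 2,4-bis(benzyloxy)-6-methylbenzoic acid | Cc1cc(OCc2ccccc2)cc(OCc2ccccc2)c1C(=O)O | intermediate
4 | tert-butyl 2,4-dihydroxy-6-methylbenzoate (tert-butyl orsellinate) | Cc1cc(O)cc(O)c1C(=O)OC(C)(C)C | intermediate
5 | tert-butyl 4-{[2,4-bis(benzyloxy)-6-methylbenzoyl]oxy}-2-hydroxy-6-methylbenzoate | Cc1cc(OCc2ccccc2)cc(OCc2ccccc2)c1C(=O)Oc1cc(C)c(C(=O)OC(C)(C)C)c(O)c1 | intermediate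
6 | tert-butyl 4-[(2,4-dihydroxy-6-methylbenzoyl)oxy]-2-hydroxy-6-methylbenzoate (tert-butyl lecanorate) | Cc1cc(O)cc(O)c1C(=O)Oc1cc(C)c(C(=O)OC(C)(C)C)c(O)c1 | intermediate
7 | tert-butyl 4-{[4-{[2,4-bis(benzyloxy)-6-methylbenzoyl]oxy}-2-hydroxy-6-methylbenzoyl]oxy}-2-hydroxy-6-methylbenzoate | Cc1cc(OCc2ccccc2)cc(OCc2ccccc2)c1C(=O)Oc1cc(C)c(C(=O)Oc2cc(C)c(C(=O)OC(C)(C)C)c(O)c2)c(O)c1 | intermediate
8 | tert-butyl 4-{[4-[(2,4-dihydroxy-6-methylbenzoyl)oxy]-2-hydroxy-6-methylbenzoyl]oxy}-2-hydroxy-6-methylbenzoate (tert-butyl gyrophorate) | Cc1cc(O)cc(O)c1C(=O)Oc1cc(C)c(C(=O)Oc2cc(C)c(C(=O)OC(C)(C)C)c(O)c2)c(O)c1 | intermediate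
9 | tert-butyl 3,5-dibromo-4-{[3,5-dibromo-4-[(3,5-dibromo-2,4-dihydroxy-6-methylbenzoyl)oxy]-2-hydroxy-6-methylbenzoyl]oxy}-2-hydroxy-6-methylbenzoate | Cc1c(Br)c(O)c(Br)c(O)c1C(=O)Oc1c(Br)c(C)c(C(=O)Oc2c(Br)c(C)c(C(=O)OC(C)(C)C)c(O)c2Br)c(O)c1Br | intermediate
10 | tert-butyl 3,5-dibromo-4-{[3,5-dibromo-4-{[3,5-dibromo-2,4-bis(methoxymethoxy)-6-methylbenzoyl]oxy}-2-(methoxymethoxy)-6-methylbenzoyl]oxy}-2-(methoxymethoxy)-6-methylbenzoate | Cc1c(Br)c(OCOC)c(Br)c(OCOC)c1C(=O)Oc1c(Br)c(C)c(C(=O)Oc2c(Br)c(C)c(C(=O)OC(C)(C)C)c(OCOC)c2Br)c(OCOC)c1Br | intermediate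
11 | trimethylboroxine | CB1OB(C)OB(C)O1 | starting material
12 | tert-butyl 4-{[4-{[2,4-bis(methoxymethoxy)-3,5,6-trimethylbenzoyl]oxy}-2-(methoxymethoxy)-3,5,6-trimethylbenzoyl]oxy}-2-(methoxymethoxy)-3,5,6-trimethylbenzoate | Cc1c(C)c(OCOC)c(C)c(OCOC)c1C(=O)Oc1c(C)c(C)c(C(=O)Oc2c(C)c(C)c(C(=O)OC(C)(C)C)c(OCOC)c2C)c(OCOC)c1C | intermediate
13 | 4-{[4-[(2,4-dihydroxy-3,5,6-trimethylbenzoyl)oxy]-2-hydroxy-3,5,6-trimethylbenzoyl]oxy}-2-hydroxy-3,5,6-trimethylbenzoic acid | Cc1c(C)c(O)c(C)c(O)c1C(=O)Oc1c(C)c(C)c(C(=O)Oc2c(C)c(C)c(C(=O)O)c(O)c2C)c(O)c1C | intermediate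
14 | thielavin Z8, 3-hydroxy-2,5,6-trimethylphenyl 4-[(2,4-dihydroxy-3,5,6-trimethylbenzoyl)oxy]-2-hydroxy-3,5,6-trimethylbenzoate | Cc1cc(O)c(C)c(OC(=O)c2c(C)c(C)c(OC(=O)c3c(C)c(C)c(O)c(C)c3O)c(C)c2O)c1C | target

Total step count: 12. Longest linear sequence: 11 steps (steps 1, 2 and 4 to 12, from orsellinic acid through 3 to 14).

Steps most likely to fail

1. Step 10. The sixfold coupling may stall at partly methylated stages while protodebromination takes over, or the phosphate base may cleave the 2,6-dibromoaryl esters before they are methylated. The fallback changes the organometallic partner and the transmetalation mechanism: setting out from 10, a base-free Negishi coupling with MeZnCl (12 equiv) and Pd(P(t-Bu)3)2 in THF/NMP at 60 °C should deliver 12 directly, since methylzinc chloride leaves aryl esters, the tert-butyl ester and MOM ethers untouched; it makes no new compound (F0) and comes back to the route at 12.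

2. Step 12. Loss of CO2 from the ring C acid, whose para oxygen is acylated and therefore only weakly donating, may be slow enough that forcing temperatures bring phenol oxidation by silver or acyl migration between phenols. The fallback removes the carboxyl by ipso substitution instead of heat. Setting out from 13, NBS (1.05 equiv) in MeCN at 0 °C to rt with a thiosulfate work-up should effect bromodecarboxylation at C1 of ring C (the only position where an electrophile can end irreversibly) to give 4-bromo-3-hydroxy-2,5,6-trimethylphenyl 4-[(2,4-dihydroxy-3,5,6-trimethylbenzoyl)oxy]-2-hydroxy-3,5,6-trimethylbenzoate F1. Hydrodebromination with H2, Pd/C and NaOAc in THF/H2O at rt then comes back to the route at 14.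

3. Step 9. Capping may stay incomplete at the three chelated, bromine-flanked 2-hydroxyls, or phenoxides formed under base may trigger acyl transfer at the activated dibromoaryl esters. The fallback protects under neutral redox conditions with a different group. Setting out from 9, Mitsunobu etherification with benzyl alcohol, PPh3 and DIAD in THF should give the tetra-O-benzyl ether of 9 F2. The coupling of step 10 with 11 then gives the tetra-O-benzyl hexamethyl tridepside tert-butyl ester F3. Hydrogenolysis (H2, Pd/C, EtOAc) gives the hexamethyl tridepside tetraphenol tert-butyl ester F4, and TFA/CH2Cl2 cleaves the tert-butyl ester and comes back to the route at 13.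

Further compounds
F0 | step 10 | none | none
F1 | step 12 | 4-bromo-3-hydroxy-2,5,6-trimethylphenyl 4-[(2,4-dihydroxy-3,5,6-trimethylbenzoyl)oxy]-2-hydroxy-3,5,6-trimethylbenzoate | Cc1c(C)c(O)c(C)c(O)c1C(=O)Oc1c(C)c(C)c(C(=O)Oc2c(C)c(C)c(Br)c(O)c2C)c(O)c1C
F2 | step 9 | tert-butyl 2-(benzyloxy)-4-{[2-(benzyloxy)-4-{[2,4-bis(benzyloxy)-3,5-dibromo-6-methylbenzoyl]oxy}-3,5-dibromo-6-methylbenzoyl]oxy}-3,5-dibromo-6-methylbenzoate | Cc1c(Br)c(OCc2ccccc2)c(Br)c(OCc2ccccc2)c1C(=O)Oc1c(Br)c(C)c(C(=O)Oc2c(Br)c(C)c(C(=O)OC(C)(C)C)c(OCc3ccccc3)c2Br)c(OCc2ccccc2)c1Br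
F3 | step 9 | tert-butyl 2-(benzyloxy)-4-{[2-(benzyloxy)-4-{[2,4-bis(benzyloxy)-3,5,6-trimethylbenzoyl]oxy}-3,5,6-trimethylbenzoyl]oxy}-3,5,6-trimethylbenzoate | Cc1c(C)c(OCc2ccccc2)c(C)c(OCc2ccccc2)c1C(=O)Oc1c(C)c(C)c(C(=O)Oc2c(C)c(C)c(C(=O)OC(C)(C)C)c(OCc3ccccc3)c2C)c(OCc2ccccc2)c1C
F4 | step 9 | tert-butyl 4-{[4-[(2,4-dihydroxy-3,5,6-trimethylbenzoyl)oxy]-2-hydroxy-3,5,6-trimethylbenzoyl]oxy}-2-hydroxy-3,5,6-trimethylbenzoate | Cc1c(C)c(O)c(C)c(O)c1C(=O)Oc1c(C)c(C)c(C(=O)Oc2c(C)c(C)c(C(=O)OC(C)(C)C)c(O)c2C)c(O)c1C
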